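## Structural features

Pestallic acid J is a cyclohex-2-enone in which every ring carbon is substituted (numbering used throughout: C1 ketone, C2=C3 enone alkene, then C4, C5, C6). C2 carries an (E)-hept-1-enyl chain C1'–C7' with an (R)-acetoxy group at C6'; C3 carries CH2OH; C4 and C5 carry hydroxyls; C6 carries the (E)-CH2–CH=C(CH3)–CO2H branch C1''–C4''. The ring stereocentres C4 (R), C5 (S) and C6 (R) are contiguous and all-cis, whereas C6' (R) is remote and independent. C5–OH is β and H6 is α to the C1 ketone, so enolization toward C6 can epimerize C6 or expel the C5 oxygen, and the dienone so formed is one tautomerization from a phenol. The secondary acetate must survive beside three free hydroxyls and a free acid, which excludes basic or hydrolytic conditions late in the route. The real difficulty is C6: a carbon branch must be placed α to the ketone and cis to the C5 oxygen without passing through the C1/C6 enolate; the fully substituted C2=C3 enone comes second. The key step exploits the fact that C4/C5 is a cis-diol next to the sp2 carbon C3, the pattern of an arene cis-dihydrodiol. In that cyclohexa-1,3-diene, C6 is the diene terminus next to C5–O and C1 is the far end of the remaining allyl unit C1–C2–C3, so a two-carbon radical tethered to O5 can reach C6 only from the O5 face and the allyl radical left behind can take up oxygen at C1.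

## Logic of the disconnections

21 ⇒ 20. The O–C(CH3)3 bond of the carboxyl ester is cut. The acid is unmasked last by acidolysis, the one ester cleavage that cannot touch the C6' acetate. The gain is that no free acid is carried and no hydrolysis is ever applied to the acetate. The demand is that the β-hydroxy ketone tolerates brief strong acid.

20 ⇒ 16 + 19. The C2''=C3'' bond is cut. The C6 branch shrinks to a two-carbon unit at the aldehyde level, which in 16 is tied back to O5 as a five-membered hemiacetal. The gain is that the branch, the C5 hydroxyl and C6 are reduced to one cis-fused ring. The demand is an E-selective olefination that is not basic enough to enolize C1/C6.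

16 ⇒ 15. The O4–Si bond and the acetal C–OEt bond are restored. One acid treatment removes both. 15 has no free β-hydroxyl and its ring fusion holds C6, so all enone chemistry can be done before this point.

15 ⇒ 9 + 14. The sp2–sp2 bond C2–C1' is cut; this is the point of convergence. The gain is that the whole C1'–C7' chain, with its stereocentre and acetate, is made apart. The demand is a coupling without base strong enough to cleave the acetate or enolize the ketone.

14 ⇒ 13 ⇒ 12 ⇒ 10 + 11. In turn the C1'=C2' bond (metathesis with a vinylboron partner), the acetyl C–O bond, and the C4'–C5' bond are cut. The gain is that C6' is bought as an epoxide carbon whose C–O bond is never broken. The demand is attack at the unsubstituted epoxide carbon only.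

9 ⇒ 8 ⇒ 7. The C2–I bond, then the C3–CH2OH bond, are cut. This returns to a β-bromo enone whose bromine is the one the starting arene carried. The demand is α-iodination of an enone with a fully substituted β-carbon under weakly basic conditions.

7 ⇒ 6. The C1=O bond is traced to a C1–O–N single bond. The gain is that the ketone appears only after the C6 branch is locked in a ring. The demand is an oxidation that leaves the bromoalkene alone.

6 ⇒ 3 (through 4 and 5): the key disconnection. The C6–C1'' bond and the C1–O bond are cut together, which opens the five-membered ring. In one sentence: a two-carbon radical hung from O5 of a dearomatized bromobenzene closes onto C6, and the resulting allyl radical is oxygenated at C1. The gain is a return to a cyclohexa-1,3-diene that holds only the two bought stereocentres; C6, its branch, the C1 oxygen and the position of the later enone all come from this single operation. The demand is ring closure before radical trapping, and trapping at C1 and not at C3.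

3 ⇒ 2 ⇒ 1. The O4–Si bond, then the acetal C–O5 bond, are cut. 1 supplies C4 and C5 in the correct absolute sense, the sp2 C3 with a handle, and the diene. The demand is that the two hydroxyls are told apart.

19 ⇒ 17 (through 18). The C=P bond is cut back to a C–Br bond. The gain is a one-operation ylide from a bulk ester. The only demand is SN2 at a secondary α-bromo ester.

## Other disconnections considered

Alternative 1: cut C6–C1'' at the enolate stage (the first idea that comes to mind). Forward, the C1/C6 enolate of the enone acetonide A1 would be alkylated with the allylic bromide A2 to give A3. In that enolate the C5 oxygen is a β leaving group, so E1cB opening of the dioxolane and aromatization compete with C-alkylation. The electrophile must also approach anti to the dioxolane, which leads to the 5,6-trans epimer A3, the opposite of the target. Correcting C6 would require the same eliminating enolate again. The chosen plan never forms that enolate and takes its facial control from a ring constraint, not from a steric bias that points the wrong way.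

Alternative 2: cut C6–H back to a C5–C6 epoxide. Forward, oxidative dearomatization of a polysubstituted hydroquinone monoether would give the quinone monoketal A4; epoxidation of C5=C6 and adjustment at C4 would give the epoxy ketone A5; reductive C6–O cleavage with SmI2 would follow. C6 would then be created by protonation of a samarium enolate, for which the substrate offers no decisive facial bias, and that enolate again has the C5 oxygen in the β position. The arene needed for A4 is itself a multi-step target, and the absolute configuration would rest on an asymmetric epoxidation of a hindered dienone. This means more steps and less control at the centre that matters most.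

Alternative 3: cut C1=O and C4–O together. Forward, [4+2] addition of singlet oxygen to the 5,6-cis-disubstituted cyclohexa-1,3-diene A6 would give the endoperoxide A7, and Kornblum–DeLaMare rearrangement would give the 4-hydroxy enone. Oxygen adds to the face opposite the two cis substituents, so C4–O ends trans to C5–O; this is the C4 epimer, and repair needs inversion at a hindered allylic carbinol. The base has no clear reason to remove H1 in preference to H4, and the wrong choice puts the ketone at C4. A6 already contains the cis C5/C6 pair, so the hardest problem is moved back and not solved.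

Key step: step 3

Remark: 1 is bought as the homochiral cis-dihydrodiol produced by whole-cell (toluene dioxygenase) oxidation of bromobenzene, so the dearomatization that sets C4 and C5 precedes step 1. The acetal carbon made in step 1 and the aminoxyl-bearing C1 made in step 3 are epimer mixtures that are erased in steps 13 and 4.

## Steps

Step 1
Reactants: 1 (1S,2S)-3-bromocyclohexa-3,5-diene-1,2-diol
Product: 2 (1S,6S)-2-bromo-6-(1-ethoxy-2-iodoethoxy)cyclohexa-2,4-dien-1-ol (O5 mixed iodoacetal; both acetal epimers)
Conditions: ethyl vinyl ether (1.2 equiv), NIS (1.05 equiv), NaHCO3 (solid), CH2Cl2, −40 → −20 °C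
Reagents that add atoms: ethyl vinyl ether C=COCC; N-iodosuccinimide O=C1CCC(=O)N1I
Why: Haloacetal formation (iodoalkoxylation of an enol ether): the iodo-oxocarbenium ion should be captured by the less hindered hydroxyl on C5, remote from the bromine-bearing C3, under near-neutral conditions that should not dehydrate the dihydrodiol; the new acetal stereocentre is of no consequence.

Step 2
Reactants: 2 (1S,6S)-2-bromo-6-(1-ethoxy-2-iodoethoxy)cyclohexa-2,4-dien-1-ol
Product: 3 tert-butyl{[(1S,6S)-2-bromo-6-(1-ethoxy-2-iodoethoxy)cyclohexa-2,4-dien-1-yl]oxy}dimethylsilane (O4 silyl ether of 2)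
Conditions: TBSOTf (1.2 equiv), 2,6-lutidine (2 equiv), CH2Cl2, −78 °C
Reagents that add atoms: tert-butyldimethylsilyl trifluoromethanesulfonate C[Si](C)(OS(=O)(=O)C(F)(F)F)C(C)(C)C
Why: Standard silylation of a hindered secondary alcohol at low temperature in the presence of a hindered base; it removes the last free hydroxyl and places a bulky group beside C3, which should help steer the oxygenation of step 3 to C1.

Step 3
Reactants: 3 tert-butyl{[(1S,6S)-2-bromo-6-(1-ethoxy-2-iodoethoxy)cyclohexa-2,4-dien-1-yl]oxy}dimethylsilane
Product: 6 cis-fused 6-bromo-7-(tert-butyldimethylsilyloxy)-2-ethoxy-4-[(2,2,6,6-tetramethylpiperidin-1-yl)oxy]-2,3,3a,4,7,7a-hexahydrobenzofuran, via primary alkyl radical 4 (not isolated), via allyl radical 5 (not isolated)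
Conditions: Bu3SnH (1.5 equiv, syringe pump), TEMPO (3 equiv, in portions), benzene (0.01 M), 70 °C
Reagents that add atoms: TEMPO (2,2,6,6-tetramethylpiperidin-1-oxyl) CC1(C)CCCC(C)(C)N1[O]
Why: The closest known reaction type is the Ueno–Stork haloacetal radical cyclization, here terminated by aminoxyl trapping as in tin hydride/TEMPO cyclization–oxygenations. Bu3Sn•, formed from Bu3SnH and TEMPO, abstracts iodine from 3 to give the primary radical 4. Radical 4 closes the tetrahydrofuran ring in the 5-exo-trig mode onto C6, the diene terminus, which should be faster than closure onto an isolated alkene because the product 5 is an allyl radical spread over C1–C2–C3; the 6-endo mode (attack at C1) would give an unstabilized radical and is not expected. A three-atom tether anchored on O5 can reach C6 only from the O5 face, so the new ring is cis-fused and the C6–C1'' bond is cis to C5–O: C6 is set by C5 through the ring constraint alone. Radical 5 then couples with the persistent aminoxyl at C1, the secondary terminus remote from the bromine and the silyloxy group; coupling at C3 would give a crowded α-bromo alkoxyamine, and because allylic alkoxyamines form reversibly at this temperature the more stable C1 isomer with the intact vinyl bromide should accumulate. The selectivity needed is cyclization before trapping, which the fast closure onto the diene, high dilution and a low stationary aminoxyl concentration should secure. The configuration at C1 is immaterial because C1 becomes the ketone in step 4.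

Step 4
Reactants: 6 cis-fused 6-bromo-7-(tert-butyldimethylsilyloxy)-2-ethoxy-4-[(2,2,6,6-tetramethylpiperidin-1-yl)oxy]-2,3,3a,4,7,7a-hexahydrobenzofuran
Product: 7 cis-fused 6-bromo-7-(tert-butyldimethylsilyloxy)-2-ethoxy-3,3a,7,7a-tetrahydrobenzofuran-4(2H)-one
Conditions: mCPBA (1.5 equiv), CH2Cl2, 0 °C → rt
Reagents that add atoms: none
Why: Oxidative cleavage of a secondary alkoxyamine (N-oxidation, then Cope-type elimination across O–N) should give the ketone directly as the β-bromo enone; the electron-poor bromoalkene should resist epoxidation, and the cis ring fusion now locks C6 against epimerization.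

Step 5
Reactants: 7 cis-fused 6-bromo-7-(tert-butyldimethylsilyloxy)-2-ethoxy-3,3a,7,7a-tetrahydrobenzofuran-4(2H)-one
Product: 8 cis-fused 7-(tert-butyldimethylsilyloxy)-2-ethoxy-6-(hydroxymethyl)-3,3a,7,7a-tetrahydrobenzofuran-4(2H)-one
Conditions: Bu3SnCH2OH (1.3 equiv), Pd(PPh3)4 (5 mol%), 1,4-dioxane, 80 °C
Reagents that add atoms: (tributylstannyl)methanol OC[Sn](CCCC)(CCCC)CCCC
Why: Stille hydroxymethylation; a β-bromo enone undergoes oxidative addition readily, and the neutral conditions should leave the β-alkoxy ketone and the acetal untouched.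

Step 6
Reactants: 8 cis-fused 7-(tert-butyldimethylsilyloxy)-2-ethoxy-6-(hydroxymethyl)-3,3a,7,7a-tetrahydrobenzofuran-4(2H)-one
Product: 9 cis-fused 7-(tert-butyldimethylsilyloxy)-2-ethoxy-6-(hydroxymethyl)-5-iodo-3,3a,7,7a-tetrahydrobenzofuran-4(2H)-one
Conditions: I2 (2 equiv), pyridine/CH2Cl2 (1:1), DMAP (0.2 equiv), 0 °C → rt
Reagents that add atoms: iodine II
Why: Amine-mediated α-iodination of an enone (conjugate addition of the amine, iodination of the enolate, elimination); pyridine is too weak a base to enolize toward C6, and the free primary alcohol is tolerated.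

Step 7
Reactants: 10 (R)-2-methyloxirane; 11 but-3-enylmagnesium bromide
Product: 12 (R)-hept-6-en-2-ol
Conditions: CuI (10 mol%), THF, −30 → 0 °C; then 1 M aq. HCl
Reagents that add atoms: none
Why: Copper-catalysed opening of a terminal epoxide by a Grignard reagent at the unsubstituted carbon; the C–O bond of the stereocentre is not touched, so the (R) centre of 10 becomes C6' (R).

Step 8
Reactants: 12 (R)-hept-6-en-2-ol
Product: 13 (R)-hept-6-en-2-yl acetate
Conditions: Ac2O, Et3N, DMAP (cat.), CH2Cl2, 0 °C → rt
Reagents that add atoms: acetic anhydride CC(=O)OC(C)=O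
Why: Standard acylation; installing the acetate before fragment union avoids any late differentiation among four hydroxyls.

Step 9
Reactants: 13 (R)-hept-6-en-2-yl acetate
Product: 14 (R,E)-7-(4,4,5,5-tetramethyl-1,3,2-dioxaborolan-2-yl)hept-6-en-2-yl acetate
Conditions: vinylboronic acid pinacol ester (2 equiv), second-generation Grubbs catalyst RuCl2(=CHPh)(PCy3)(H2IMes) (3 mol%), CH2Cl2, 40 °C
Reagents that add atoms: 4,4,5,5-tetramethyl-2-vinyl-1,3,2-dioxaborolane C=CB1OC(C)(C)C(C)(C)O1
Why: Olefin cross-metathesis of a terminal alkene with a vinylboronate, which should give the (E)-alkenylboronate under thermodynamic control with loss of ethene.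

Step 10
Reactants: 9 cis-fused 7-(tert-butyldimethylsilyloxy)-2-ethoxy-6-(hydroxymethyl)-5-iodo-3,3a,7,7a-tetrahydrobenzofuran-4(2H)-one; 14 (R,E)-7-(4,4,5,5-tetramethyl-1,3,2-dioxaborolan-2-yl)hept-6-en-2-yl acetate
Product: 15 cis-fused 5-[(1E,6R)-6-acetoxyhept-1-en-1-yl]-7-(tert-butyldimethylsilyloxy)-2-ethoxy-6-(hydroxymethyl)-3,3a,7,7a-tetrahydrobenzofuran-4(2H)-one
Conditions: PdCl2(PhCN)2 (5 mol%), AsPh3 (10 mol%), Ag2O (1.5 equiv), THF/H2O (8:1), rt
Reagents that add atoms: none
Why: Suzuki–Miyaura coupling of an α-iodo enone with an alkenylboronate, promoted by Ag2O in place of a soluble base, which should spare the acetate and the β-alkoxy ketone; the alkene geometry of 14 is retained.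

Step 11
Reactants: 15 cis-fused 5-[(1E,6R)-6-acetoxyhept-1-en-1-yl]-7-(tert-butyldimethylsilyloxy)-2-ethoxy-6-(hydroxymethyl)-3,3a,7,7a-tetrahydrobenzofuran-4(2H)-one
Product: 16 cis-fused 5-[(1E,6R)-6-acetoxyhept-1-en-1-yl]-2,7-dihydroxy-6-(hydroxymethyl)-3,3a,7,7a-tetrahydrobenzofuran-4(2H)-one (lactol; both anomers)
Conditions: 48% aq. HF, MeCN/H2O, 0 °C → rt
Reagents that add atoms: water O
Why: Acid-mediated desilylation and hydrolysis of the 2-ethoxytetrahydrofuran acetal in one operation; the secondary acetate should be stable to aqueous acid of this strength, and C5–O stays masked as the lactol ring oxygen.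

Step 12
Reactants: 17 tert-butyl 2-bromopropanoate (racemic)
Product: 19 tert-butyl 2-(triphenylphosphoranylidene)propanoate, via phosphonium bromide 18 (not isolated)
Conditions: PPh3, toluene, 80 °C; then aq. NaOH, CH2Cl2, 0 °C
Reagents that add atoms: triphenylphosphine c1ccc(cc1)P(c1ccccc1)c1ccccc1
Why: SN2 quaternization of phosphorus, then deprotonation of the acidic α-CH, gives the ester-stabilized ylide; the stereocentre of 17 is lost, so the racemate serves.

Step 13
Reactants: 16 cis-fused 5-[(1E,6R)-6-acetoxyhept-1-en-1-yl]-2,7-dihydroxy-6-(hydroxymethyl)-3,3a,7,7a-tetrahydrobenzofuran-4(2H)-one; 19 tert-butyl 2-(triphenylphosphoranylidene)propanoate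
Product: 20 tert-butyl (E)-4-[(1R,5R,6S)-3-[(1E,6R)-6-acetoxyhept-1-en-1-yl]-5,6-dihydroxy-4-(hydroxymethyl)-2-oxocyclohex-3-en-1-yl]-2-methylbut-2-enoate
Conditions: toluene, PhCO2H (10 mol%), 60 °C
Reagents that add atoms: none
Why: Wittig olefination of a lactol through its open hydroxy-aldehyde form; the α-methyl ester-stabilized ylide should give the (E)-trisubstituted enoate and is too weak a base to enolize the ketone, and the ring opening sets free C5–OH.

Step 14
Reactants: 20 tert-butyl (E)-4-[(1R,5R,6S)-3-[(1E,6R)-6-acetoxyhept-1-en-1-yl]-5,6-dihydroxy-4-(hydroxymethyl)-2-oxocyclohex-3-en-1-yl]-2-methylbut-2-enoate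
Product: 21 pestallic acid J
Conditions: TFA/CH2Cl2 (1:4), 0 °C
Reagents that add atoms: none
Why: Acidolysis of a tert-butyl ester with loss of 2-methylpropene; a secondary acetate is inert to these conditions, so the acid is set free without any hydrolytic step.

## Compound list

1 | (1S,2S)-3-bromocyclohexa-3,5-diene-1,2-diol | C1=C(Br)[C@@H](O)[C@@H](O)C=C1 | starting material
2 | (1S,6S)-2-bromo-6-(1-ethoxy-2-iodoethoxy)cyclohexa-2,4-dien-1-ol (O5 iodoacetal, acetal carbon undefined) | C1=C(Br)[C@@H](O)[C@@H](OC(CI)OCC)C=C1 | intermediate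
3 | tert-butyl{[(1S,6S)-2-bromo-6-(1-ethoxy-2-iodoethoxy)cyclohexa-2,4-dien-1-yl]oxy}dimethylsilane | C1=C(Br)[C@@H](O[Si](C)(C)C(C)(C)C)[C@@H](OC(CI)OCC)C=C1 | intermediate
4 | primary alkyl radical from 3 (iodine removed, CH2• on the acetal side chain) | C1=C(Br)[C@@H](O[Si](C)(C)C(C)(C)C)[C@@H](OC([CH2])OCC)C=C1 | intermediate (not isolated)
5 | cis-fused bicyclic allyl radical (tetrahydrofuran closed on C6; radical drawn at C1, delocalized to C3) | C1=C(Br)[C@@H](O[Si](C)(C)C(C)(C)C)[C@H]2OC(OCC)C[C@H]2[CH]1 | intermediate (not isolated)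
6 | cis-fused 6-bromo-7-(tert-butyldimethylsilyloxy)-2-ethoxy-4-[(2,2,6,6-tetramethylpiperidin-1-yl)oxy]-2,3,3a,4,7,7a-hexahydrobenzofuran (H3a/H7a cis, O7 cis to O1; C3a = target C6, C7a = target C5, C7 = target C4; C2 and C4 undefined) | C1=C(Br)[C@@H](O[Si](C)(C)C(C)(C)C)[C@H]2OC(OCC)C[C@H]2C1ON1C(C)(C)CCCC1(C)C | intermediate
7 | cis-fused 6-bromo-7-(tert-butyldimethylsilyloxy)-2-ethoxy-3,3a,7,7a-tetrahydrobenzofuran-4(2H)-one (ring configuration as in 6; C2 undefined) | C1=C(Br)[C@@H](O[Si](C)(C)C(C)(C)C)[C@H]2OC(OCC)C[C@H]2C1=O | intermediate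
8 | cis-fused 7-(tert-butyldimethylsilyloxy)-2-ethoxy-6-(hydroxymethyl)-3,3a,7,7a-tetrahydrobenzofuran-4(2H)-one | C1=C(CO)[C@@H](O[Si](C)(C)C(C)(C)C)[C@H]2OC(OCC)C[C@H]2C1=O | intermediate
9 | cis-fused 7-(tert-butyldimethylsilyloxy)-2-ethoxy-6-(hydroxymethyl)-5-iodo-3,3a,7,7a-tetrahydrobenzofuran-4(2H)-one | IC1=C(CO)[C@@H](O[Si](C)(C)C(C)(C)C)[C@H]2OC(OCC)C[C@H]2C1=O | intermediate
10 | (R)-2-methyloxirane | C[C@@H]1CO1 | starting material
11 | but-3-enylmagnesium bromide | C=CCC[Mg]Br | starting material
12 | (R)-hept-6-en-2-ol | C[C@@H](O)CCCC=C | intermediate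
13 | (R)-hept-6-en-2-yl acetate | CC(=O)O[C@H](C)CCCC=C | intermediate
14 | (R,E)-7-(4,4,5,5-tetramethyl-1,3,2-dioxaborolan-2-yl)hept-6-en-2-yl acetate | CC(=O)O[C@H](C)CCC/C=C/B1OC(C)(C)C(C)(C)O1 | intermediate
15 | cis-fused 5-[(1E,6R)-6-acetoxyhept-1-en-1-yl]-7-(tert-butyldimethylsilyloxy)-2-ethoxy-6-(hydroxymethyl)-3,3a,7,7a-tetrahydrobenzofuran-4(2H)-one | CC(=O)O[C@H](C)CCC/C=C/C1=C(CO)[C@@H](O[Si](C)(C)C(C)(C)C)[C@H]2OC(OCC)C[C@H]2C1=O | intermediate
16 | cis-fused 5-[(1E,6R)-6-acetoxyhept-1-en-1-yl]-2,7-dihydroxy-6-(hydroxymethyl)-3,3a,7,7a-tetrahydrobenzofuran-4(2H)-one (lactol, anomeric carbon undefined) | CC(=O)O[C@H](C)CCC/C=C/C1=C(CO)[C@@H](O)[C@H]2OC(O)C[C@H]2C1=O | intermediate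
17 | tert-butyl 2-bromopropanoate (racemic) | CC(Br)C(=O)OC(C)(C)C | starting material
18 | (1-tert-butoxy-1-oxopropan-2-yl)triphenylphosphonium bromide | CC(C(=O)OC(C)(C)C)[P+](c1ccccc1)(c1ccccc1)c1ccccc1.[Br-] | intermediate (not isolated)
19 | tert-butyl 2-(triphenylphosphoranylidene)propanoate | CC(C(=O)OC(C)(C)C)=P(c1ccccc1)(c1ccccc1)c1ccccc1 | intermediate
20 | tert-butyl (E)-4-[(1R,5R,6S)-3-[(1E,6R)-6-acetoxyhept-1-en-1-yl]-5,6-dihydroxy-4-(hydroxymethyl)-2-oxocyclohex-3-en-1-yl]-2-methylbut-2-enoate | CC(=O)O[C@H](C)CCC/C=C/C1=C(CO)[C@@H](O)[C@@H](O)[C@@H](C/C=C(\C)C(=O)OC(C)(C)C)C1=O | intermediate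
21 | pestallic acid J, (E)-4-[(1R,5R,6S)-3-[(1E,6R)-6-acetoxyhept-1-en-1-yl]-5,6-dihydroxy-4-(hydroxymethyl)-2-oxocyclohex-3-en-1-yl]-2-methylbut-2-enoic acid | CC(=O)O[C@H](C)CCC/C=C/C1=C(CO)[C@@H](O)[C@@H](O)[C@@H](C/C=C(\C)C(=O)O)C1=O | target

## Step count and least certain steps

Total: 14 steps. Longest linear sequence: 10 steps (steps 1, 2, 3, 4, 5, 6, 10, 11, 13, 14 from 1).

Step 3 (key step). The most likely failures are capture of radical 4 by the aminoxyl before ring closure (the two rates are of similar order unless the aminoxyl concentration is kept low) and coupling of radical 5 at C3 instead of C1, which would destroy the vinyl bromide. Fallback, from 3 back to 7: the cyclization is run reductively (Bu3SnH by syringe pump, AIBN, benzene, 80 °C), so that radical 5 takes hydrogen at its less hindered terminus C1. This should give the cis-fused 6-bromo-7-(tert-butyldimethylsilyloxy)-2-ethoxy-2,3,3a,4,7,7a-hexahydrobenzofuran F1. The C1 methylene of F1 is then oxidized at the allylic position (CrO3, 3,5-dimethylpyrazole, CH2Cl2, −20 °C) to reach 7. The C–C bond formation is thereby separated from the oxygenation.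

Step 1. The most likely failures are poor discrimination between the two hydroxyls by a very reactive oxocarbenium ion, and acid-triggered exchange of the new mixed acetal with the neighbouring free C4 hydroxyl to a cyclic acetal. Fallback, from 1 back to 3: the C5 hydroxyl is first acylated selectively with a bulky reagent (pivaloyl chloride, pyridine, CH2Cl2, −30 °C) to give (1S,6S)-5-bromo-6-hydroxycyclohexa-2,4-dien-1-yl pivalate F2. O4 is silylated (TBSOTf, 2,6-lutidine, −78 °C) to give (1S,6S)-5-bromo-6-(tert-butyldimethylsilyloxy)cyclohexa-2,4-dien-1-yl pivalate F3. The ester is removed reductively (i-Bu2AlH, CH2Cl2, −78 °C) to give (1S,6S)-5-bromo-6-(tert-butyldimethylsilyloxy)cyclohexa-2,4-dien-1-ol F4. The only free hydroxyl of F4 is then converted into the iodoacetal under the conditions of step 1, which gives 3 with no neighbouring hydroxyl to interfere.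

Step 6. The most likely failure is slow or incomplete iodination, because the amine must first add to the fully substituted β-carbon C3 that is flanked by the silyloxy group. Fallback, from 8 back to 15: bromine is added across C2=C3 (Br2, CH2Cl2, −78 °C) to give the 5,6-dibromo-7-(tert-butyldimethylsilyloxy)-2-ethoxy-6-(hydroxymethyl)hexahydrobenzofuran-4(2H)-one F5, which is not isolated. Hydrogen bromide is removed with Et3N at 0 °C to give the cis-fused 5-bromo-7-(tert-butyldimethylsilyloxy)-2-ethoxy-6-(hydroxymethyl)-3,3a,7,7a-tetrahydrobenzofuran-4(2H)-one F6, a path that needs no nucleophilic attack at C3. F6 is coupled with 14 under the conditions of step 10 to give 15.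

Step 14. The most likely failure is acid-promoted loss of the C5 hydroxyl through the enol, followed by aromatization, while the tert-butyl ester is being cleaved. Fallback, from 16 back to 21 (it also makes step 12 unnecessary): the lactol is olefinated with commercial 2-(triphenylphosphoranylidene)propanal (toluene, 60 °C) to give (E)-4-[(1R,5R,6S)-3-[(1E,6R)-6-acetoxyhept-1-en-1-yl]-5,6-dihydroxy-4-(hydroxymethyl)-2-oxocyclohex-3-en-1-yl]-2-methylbut-2-enal F7. The aldehyde is taken to the acid by Pinnick oxidation (NaClO2, NaH2PO4, 2-methylbut-2-ene, t-BuOH/H2O, 0 °C), which gives 21 at weakly acidic pH with no ester to cleave.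

## Further compounds

F1 | step 3 | cis-fused 6-bromo-7-(tert-butyldimethylsilyloxy)-2-ethoxy-2,3,3a,4,7,7a-hexahydrobenzofuran | C1=C(Br)[C@@H](O[Si](C)(C)C(C)(C)C)[C@H]2OC(OCC)C[C@H]2C1
F2 | step 1 | (1S,6S)-5-bromo-6-hydroxycyclohexa-2,4-dien-1-yl pivalate | C1=C(Br)[C@@H](O)[C@@H](OC(=O)C(C)(C)C)C=C1
F3 | step 1 | (1S,6S)-5-bromo-6-(tert-butyldimethylsilyloxy)cyclohexa-2,4-dien-1-yl pivalate | C1=C(Br)[C@@H](O[Si](C)(C)C(C)(C)C)[C@@H](OC(=O)C(C)(C)C)C=C1
F4 | step 1 | (1S,6S)-5-bromo-6-(tert-butyldimethylsilyloxy)cyclohexa-2,4-dien-1-ol | C1=C(Br)[C@@H](O[Si](C)(C)C(C)(C)C)[C@@H](O)C=C1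
F5 | step 6 | 5,6-dibromo-7-(tert-butyldimethylsilyloxy)-2-ethoxy-6-(hydroxymethyl)hexahydrobenzofuran-4(2H)-one (C5 and C6 of the bicycle undefined) | BrC1C(Br)(CO)[C@@H](O[Si](C)(C)C(C)(C)C)[C@H]2OC(OCC)C[C@H]2C1=O
F6 | step 6 | cis-fused 5-bromo-7-(tert-butyldimethylsilyloxy)-2-ethoxy-6-(hydroxymethyl)-3,3a,7,7a-tetrahydrobenzofuran-4(2H)-one | BrC1=C(CO)[C@@H](O[Si](C)(C)C(C)(C)C)[C@H]2OC(OCC)C[C@H]2C1=O
F7 | step 14 | (E)-4-[(1R,5R,6S)-3-[(1E,6R)-6-acetoxyhept-1-en-1-yl]-5,6-dihydroxy-4-(hydroxymethyl)-2-oxocyclohex-3-en-1-yl]-2-methylbut-2-enal | CC(=O)O[C@H](C)CCC/C=C/C1=C(CO)[C@@H](O)[C@@H](O)[C@@H](C/C=C(\C)C=O)C1=O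
A1 | alternative 1 | cis-4,5-(isopropylidenedioxy)-3-[(tert-butyldimethylsilyloxy)methyl]cyclohex-2-en-1-one (C4, C5 as in 21) | C1=C(CO[Si](C)(C)C(C)(C)C)[C@H]2OC(C)(C)O[C@H]2CC1=O
A2 | alternative 1 | tert-butyl (E)-4-bromo-2-methylbut-2-enoate | BrC/C=C(\C)C(=O)OC(C)(C)C
A3 | alternative 1 | C6-alkylated enone acetonide with the branch trans to O5 (C6 epimer of the required series) | C1=C(CO[Si](C)(C)C(C)(C)C)[C@H]2OC(C)(C)O[C@H]2[C@H](C/C=C(\C)C(=O)OC(C)(C)C)C1=O
A4 | alternative 2 | quinone monoketal, tert-butyl (E)-4-[5-[(tert-butyldimethylsilyloxy)methyl]-4,4-dimethoxy-1-oxocyclohexa-2,5-dien-2-yl]-2-methylbut-2-enoate | O=C1C=C(CO[Si](C)(C)C(C)(C)C)C(OC)(OC)C=C1C/C=C(\C)C(=O)OC(C)(C)C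
A5 | alternative 2 | C5–C6 epoxy ketone with the epoxide oxygen cis to the C4 hydroxyl and the branch on C6 | C1=C(CO[Si](C)(C)C(C)(C)C)[C@@H](O)[C@H]2O[C@@]2(C/C=C(\C)C(=O)OC(C)(C)C)C1=O
A6 | alternative 3 | 5,6-cis-disubstituted cyclohexa-1,3-diene (C5 silyloxy, C6 branch, C3 silyloxymethyl) | C1C(CO[Si](C)(C)C(C)(C)C)=C[C@@H](O[Si](C)(C)C(C)(C)C)[C@@H](C/C=C(\C)C(=O)OC(C)(C)C)C=1
A7 | alternative 3 | C1–C4 endoperoxide of A6 with the peroxide bridge anti to the C5 and C6 substituents | C1(CO[Si](C)(C)C(C)(C)C)=C[C@H]2OO[C@@H]1[C@@H](O[Si](C)(C)C(C)(C)C)[C@H]2C/C=C(\C)C(=O)OC(C)(C)C
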